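The benzene ring, the only ring, is built rather than functionalised: its C5–C6 bond is formed by a Moore rearrangement, the thermal 4π-opening/6π-closure of a 4-alkenyl-4-hydroxycyclobutenone. The step exploits the fact that ring atoms C2(OH)–C3(OMe)–C4(H)–C5(OH) are the four carbons of methyl semisquarate, while C1 (bearing the side chain) and C6(H) are a 1,1-disubstituted vinyl group. One thermolysis therefore delivers the correctly substituted methoxyhydroquinone. Its precursor is the adduct of the semisquarate with a 2-lithioalkene that carries the (R)-silyloxy stereocentre from an enantioselective 2-bromoallylation of dodecanal. The quinone then serves as a phenol-free relay for acetylation.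

Key step: step 6

Remark: arene numbering is C1 (side chain), C2 (OH), C3 (OMe), C4 (H), C5 (OH), C6 (H). In step 1 the ligand antipode is the one that gives the R alcohol, to be confirmed by Mosher ester analysis of 3.

Step 1
Reactants: 1 dodecanal; 2 2,3-dibromoprop-1-ene
Product: 3 (4R)-2-bromopentadec-1-en-4-ol
Conditions: CrCl2 (10 mol %), chiral N-[2-(4-isopropyl-4,5-dihydrooxazol-2-yl)phenyl]sulfonamide ligand (11 mol %), proton sponge, cobalt phthalocyanine Co(C32H16N8) (cat.), Mn powder, (C5H5)2ZrCl2, LiCl, MeCN, rt; aq. work-up
Reagents that add atoms: none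
Why: This is a catalytic asymmetric Nozaki–Hiyama–Kishi-type 2-haloallylation, known for aliphatic aldehydes, in which the cobalt co-catalyst activates only the allylic C–Br bond of 2, the ligand-bound 2-bromoallylchromium species should add to the Si face of the aldehyde through a closed six-membered transition state to set the R carbinol centre, and the vinyl bromide stays intact because no nickel is present.

Step 2
Reactants: 3 (4R)-2-bromopentadec-1-en-4-ol
Product: 4 (4R)-2-bromo-4-(tert-butyldimethylsilyloxy)pentadec-1-ene
Conditions: TBSCl, imidazole, DMF, rt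
Reagents that add atoms: tert-butyldimethylsilyl chloride, CC(C)(C)[Si](C)(C)Cl
Why: Imidazole-promoted silylation of a secondary alcohol is routine, the silyl ether withstands tert-butyllithium, heat and Ag2O, and the C–O bond of the stereocentre is not touched.

Step 3
Reactants: 5 dimethyl squarate (3,4-dimethoxycyclobut-3-ene-1,2-dione)
Product: 6 4-hydroxy-2,3-dimethoxycyclobut-2-en-1-one (racemic)
Conditions: LiAlH(OtBu)3, THF, −78 → −20 °C; H2O quench
Reagents that add atoms: none
Why: The bulky alkoxyaluminium hydride should add once to one of the two equivalent vinylogous-ester carbonyls at low temperature (known partial reduction of squarate esters), and the new racemic centre is lost in the next step.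

Step 4
Reactants: 6 4-hydroxy-2,3-dimethoxycyclobut-2-en-1-one
Product: 7 3-methoxycyclobut-3-ene-1,2-dione (methyl semisquarate)
Conditions: conc. HCl (cat.), CH2Cl2, rt; dry, concentrate cold, use at once
Reagents that add atoms: none
Why: Acid-catalysed ionisation of the allylic hydroxyl gives a methoxy-stabilised cyclobutenyl cation that recaptures the released water at the far methoxy-bearing carbon and expels methanol, a net 1,3-carbonyl transposition established for the higher semisquarate esters.

Step 5
Reactants: 4 (4R)-2-bromo-4-(tert-butyldimethylsilyloxy)pentadec-1-ene; 7 3-methoxycyclobut-3-ene-1,2-dione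
Product: 9 4-[(4R)-4-(tert-butyldimethylsilyloxy)pentadec-1-en-2-yl]-4-hydroxy-3-methoxycyclobut-2-en-1-one (both carbinol epimers), via alkenyllithium 8 (not isolated)
Conditions: t-BuLi (2.1 equiv), Et2O, −78 °C; cannulate into 7, THF, −78 °C; aq. NH4Cl at −78 °C; chromatography on Et3N-deactivated silica
Reagents that add atoms: none
Why: Bromine–lithium exchange gives the 2-lithioalkene, which should add 1,2 to the more electrophilic carbonyl of 7 (the one next to C–OMe, not the vinylogous-ester carbonyl) as organolithiums do with 3-alkoxycyclobutenediones; the new carbinol centre forms unselectively and both epimers are used because it vanishes on aromatisation, while the remote (R)-silyloxy centre is untouched.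

Step 6
Reactants: 9 4-[(4R)-4-(tert-butyldimethylsilyloxy)pentadec-1-en-2-yl]-4-hydroxy-3-methoxycyclobut-2-en-1-one
Product: 12 2-[(2R)-2-(tert-butyldimethylsilyloxy)tridecyl]-6-methoxybenzene-1,4-diol, via dienylketene 10 (not isolated), via cyclohexadienone 11 (not isolated)
Conditions: degassed toluene (0.02 M), 110 °C, Ar; concentrate and use crude
Reagents that add atoms: none
Why: Heating cleaves the C(=O)–C(OH) bond of the cyclobutenone by a conrotatory 4π electrocyclic opening to dienylketene 10, whose ketene carbon then bonds to the terminal CH2 of the 1,1-disubstituted vinyl group, creating the C5–C6 bond of the arene. The closest known reaction type is the Moore rearrangement of 4-alkenyl-4-hydroxycyclobutenones to hydroquinones. The six-membered carbocycle closes by a thermal disrotatory 6π electrocyclisation of the ketene C=C, the enol C=C and the vinyl C=C, and dienone 11 aromatises by tautomerisation. No stereocentre is created, since the carbinol carbon becomes aromatic C2 and the (R)-silyloxy centre of the side chain takes no part. The step needs the alkenyl group to rotate inward so that it lies cis to the ketene, which the preference of the hydroxyl donor for outward rotation secures; the substitution pattern (ketene carbon to C5–OH, CH to C4, C–OMe to C3, carbinol to C2–OH, vinyl carbons to C1 and C6) follows from the connectivity of 9 alone.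

Step 7
Reactants: 12 2-[(2R)-2-(tert-butyldimethylsilyloxy)tridecyl]-6-methoxybenzene-1,4-diol
Product: 13 2-[(2R)-2-(tert-butyldimethylsilyloxy)tridecyl]-6-methoxy-1,4-benzoquinone
Conditions: Ag2O, Na2SO4, Et2O, rt
Reagents that add atoms: none
Why: Ag2O is a mild neutral oxidant that converts electron-rich hydroquinones into 1,4-benzoquinones without affecting the silyl ether or the stereocentre, and using the crude thermolysate avoids handling the air-sensitive hydroquinone.

Step 8
Reactants: 13 2-[(2R)-2-(tert-butyldimethylsilyloxy)tridecyl]-6-methoxy-1,4-benzoquinone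
Product: 14 2-[(2R)-2-hydroxytridecyl]-6-methoxy-1,4-benzoquinone
Conditions: HF (48 % aq.), MeCN, 0 °C → rt
Reagents that add atoms: none
Why: Fluoride-assisted cleavage of the secondary silyl ether under mildly acidic conditions should spare the base-sensitive methoxyquinone, and the C–O bond is kept, so the R configuration is retained.

Step 9
Reactants: 14 2-[(2R)-2-hydroxytridecyl]-6-methoxy-1,4-benzoquinone
Product: 15 (2R)-1-(5-methoxy-3,6-dioxocyclohexa-1,4-dien-1-yl)tridecan-2-yl acetate
Conditions: Ac2O, pyridine, DMAP (cat.), CH2Cl2, 0 °C, dark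
Reagents that add atoms: acetic anhydride, CC(=O)OC(C)=O
Why: With both phenolic oxygens masked as quinone carbonyls the secondary alcohol is the only acylable group, so a standard nucleophile-catalysed acetylation at low temperature should give the monoacetate with retention.

Step 10
Reactants: 15 (2R)-1-(5-methoxy-3,6-dioxocyclohexa-1,4-dien-1-yl)tridecan-2-yl acetate
Product: 16 (2R)-1-(2,5-dihydroxy-3-methoxyphenyl)tridecan-2-yl acetate (CNP0331604.1)
Conditions: Na2S2O4, EtOAc/H2O, rt, Ar; degassed work-up
Reagents that add atoms: none
Why: Dithionite reduces 1,4-benzoquinones to hydroquinones within minutes in a two-phase system at room temperature and touches neither the alkyl acetate nor the stereocentre.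

Compound list
1 | dodecanal | CCCCCCCCCCCC=O | starting material
2 | 2,3-dibromoprop-1-ene | BrCC(Br)=C | starting material
3 | (4R)-2-bromopentadec-1-en-4-ol | CCCCCCCCCCC[C@H](CC(Br)=C)O | intermediate
4 | (4R)-2-bromo-4-(tert-butyldimethylsilyloxy)pentadec-1-ene | CCCCCCCCCCC[C@H](CC(Br)=C)O[Si](C)(C)C(C)(C)C | intermediate
5 | dimethyl squarate (3,4-dimethoxycyclobut-3-ene-1,2-dione) | COC1=C(OC)C(=O)C1=O | starting material
6 | 4-hydroxy-2,3-dimethoxycyclobut-2-en-1-one (racemic) | COC1=C(OC)C(O)C1=O | intermediate
7 | 3-methoxycyclobut-3-ene-1,2-dione | COC1=CC(=O)C1=O | intermediate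
8 | [(4R)-4-(tert-butyldimethylsilyloxy)pentadec-1-en-2-yl]lithium | CCCCCCCCCCC[C@H](CC([Li])=C)O[Si](C)(C)C(C)(C)C | intermediate (not isolated)
9 | 4-[(4R)-4-(tert-butyldimethylsilyloxy)pentadec-1-en-2-yl]-4-hydroxy-3-methoxycyclobut-2-en-1-one (both carbinol epimers) | CCCCCCCCCCC[C@H](CC(=C)C1(O)C(OC)=CC1=O)O[Si](C)(C)C(C)(C)C | intermediate
10 | (3Z,7R)-7-(tert-butyldimethylsilyloxy)-4-hydroxy-3-methoxy-5-methylideneoctadeca-1,3-dien-1-one (dienylketene) | CCCCCCCCCCC[C@H](CC(=C)/C(O)=C(OC)\C=C=O)O[Si](C)(C)C(C)(C)C | intermediate (not isolated)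
11 | 5-[(2R)-2-(tert-butyldimethylsilyloxy)tridecyl]-4-hydroxy-3-methoxycyclohexa-2,4-dien-1-one | CCCCCCCCCCC[C@H](CC1=C(O)C(OC)=CC(=O)C1)O[Si](C)(C)C(C)(C)C | intermediate (not isolated)
12 | 2-[(2R)-2-(tert-butyldimethylsilyloxy)tridecyl]-6-methoxybenzene-1,4-diol | CCCCCCCCCCC[C@H](Cc1cc(O)cc(OC)c1O)O[Si](C)(C)C(C)(C)C | intermediate
13 | 2-[(2R)-2-(tert-butyldimethylsilyloxy)tridecyl]-6-methoxy-1,4-benzoquinone | CCCCCCCCCCC[C@H](CC1=CC(=O)C=C(OC)C1=O)O[Si](C)(C)C(C)(C)C | intermediate
14 | 2-[(2R)-2-hydroxytridecyl]-6-methoxy-1,4-benzoquinone | CCCCCCCCCCC[C@H](CC1=CC(=O)C=C(OC)C1=O)O | intermediate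
15 | (2R)-1-(5-methoxy-3,6-dioxocyclohexa-1,4-dien-1-yl)tridecan-2-yl acetate | CCCCCCCCCCC[C@H](CC1=CC(=O)C=C(OC)C1=O)OC(C)=O | intermediate
16 | (2R)-1-(2,5-dihydroxy-3-methoxyphenyl)tridecan-2-yl acetate | CCCCCCCCCCC[C@H](Cc1cc(O)cc(OC)c1O)OC(C)=O | target

Total step count: 10
Longest linear sequence: 8 steps (steps 1, 2, 5, 6, 7, 8, 9, 10); steps 3 and 4 form the short second branch.

Steps most likely to fail

Step 5. What may go wrong is proton transfer from the acidic ring C–H of 7 to the alkenyllithium, competing attack at the vinylogous-ester carbonyl, and hydrolytic loss of the moisture-sensitive methyl ester before or after the addition. The fallback swaps the methyl ester for the robust isopropyl ester and installs the methoxy group last; it sets out from bromide 4 and returns at hydroxyquinone 14. Commercial diisopropyl squarate F1 is reduced with LiAlH(OtBu)3 to 4-hydroxy-2,3-diisopropoxycyclobut-2-en-1-one F2, which conc. HCl in CH2Cl2 converts into 3-isopropoxycyclobut-3-ene-1,2-dione F3. Alkenyllithium 8, made from 4 as before, is added to F3 to give the isopropoxy adduct F4. Thermolysis in toluene gives the isopropoxyhydroquinone silyl ether F5, and Ag2O gives the isopropoxyquinone silyl ether F6. Acid-catalysed vinylogous transesterification in methanol (cat. H2SO4, rt) then exchanges isopropoxy for methoxy and removes the silyl group in the same operation, giving 14.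

Step 1. What may go wrong is insufficient facial discrimination with the unbranched aldehyde, or slow turnover of the chromium catalyst, so that 3 forms with low enantiomeric purity. The fallback fixes the stereocentre by kinetic resolution instead; it sets out from dodecanal 1 and returns at silyl ether 4. Corey–Chaykovsky methylenation (trimethylsulfonium iodide, NaH, DMSO/THF) gives racemic 2-undecyloxirane F7. Hydrolytic kinetic resolution with (R,R)-N,N′-bis(3,5-di-tert-butylsalicylidene)-1,2-cyclohexanediaminocobalt acetate (trivalent cobalt, 0.55 equiv water) should leave (R)-2-undecyloxirane F8. Opening at the terminal carbon with lithium acetylide–ethylenediamine complex (LiC≡CH·H2NCH2CH2NH2) in DMSO gives (R)-pentadec-1-yn-4-ol F9, and TBSCl/imidazole gives (R)-4-(tert-butyldimethylsilyloxy)pentadec-1-yne F10. Markovnikov bromoboration of the terminal alkyne with B-bromo-9-borabicyclo[3.3.1]nonane (CH2Cl2, 0 °C), followed by protonolysis of the C–B bond with acetic acid, delivers 2-bromoalkene 4.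

Step 9. What may go wrong is attack of pyridine or DMAP on the electrophilic quinone (conjugate addition at the free ring positions or displacement of the methoxy group), with decomposition before the secondary alcohol is acetylated. The fallback avoids acylating a quinone; it leaves the route at hydroquinone 12 and returns at target 16. Desilylation of 12 with HF in MeCN gives 2-[(2R)-2-hydroxytridecyl]-6-methoxybenzene-1,4-diol F11. Exhaustive acetylation (Ac2O, pyridine, DMAP, Ar) gives the triacetate F12. Chemoselective aminolysis of the two aryl acetates with pyrrolidine (2.2 equiv, CH2Cl2, 0 °C, Ar) then gives 16, because aryl esters are cleaved far faster than the secondary alkyl acetate.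

Further compounds
F1 | step 5 | diisopropyl squarate (3,4-diisopropoxycyclobut-3-ene-1,2-dione) | CC(C)OC1=C(OC(C)C)C(=O)C1=O
F2 | step 5 | 4-hydroxy-2,3-diisopropoxycyclobut-2-en-1-one (racemic) | CC(C)OC1=C(OC(C)C)C(O)C1=O
F3 | step 5 | 3-isopropoxycyclobut-3-ene-1,2-dione | CC(C)OC1=CC(=O)C1=O
F4 | step 5 | 4-[(4R)-4-(tert-butyldimethylsilyloxy)pentadec-1-en-2-yl]-4-hydroxy-3-isopropoxycyclobut-2-en-1-one (both carbinol epimers) | CCCCCCCCCCC[C@H](CC(=C)C1(O)C(OC(C)C)=CC1=O)O[Si](C)(C)C(C)(C)C
F5 | step 5 | 2-[(2R)-2-(tert-butyldimethylsilyloxy)tridecyl]-6-isopropoxybenzene-1,4-diol | CCCCCCCCCCC[C@H](Cc1cc(O)cc(OC(C)C)c1O)O[Si](C)(C)C(C)(C)C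
F6 | step 5 | 2-[(2R)-2-(tert-butyldimethylsilyloxy)tridecyl]-6-isopropoxy-1,4-benzoquinone | CCCCCCCCCCC[C@H](CC1=CC(=O)C=C(OC(C)C)C1=O)O[Si](C)(C)C(C)(C)C
F7 | step 1 | 2-undecyloxirane (racemic) | CCCCCCCCCCCC1CO1
F8 | step 1 | (R)-2-undecyloxirane | CCCCCCCCCCC[C@@H]1CO1
F9 | step 1 | (R)-pentadec-1-yn-4-ol | CCCCCCCCCCC[C@H](CC#C)O
F10 | step 1 | (R)-4-(tert-butyldimethylsilyloxy)pentadec-1-yne | CCCCCCCCCCC[C@H](CC#C)O[Si](C)(C)C(C)(C)C
F11 | step 9 | 2-[(2R)-2-hydroxytridecyl]-6-methoxybenzene-1,4-diol | CCCCCCCCCCC[C@H](Cc1cc(O)cc(OC)c1O)O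
F12 | step 9 | (2R)-1-(2,5-diacetoxy-3-methoxyphenyl)tridecan-2-yl acetate | CCCCCCCCCCC[C@H](Cc1cc(OC(C)=O)cc(OC)c1OC(C)=O)OC(C)=O
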